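**Assumption:** (+)-catechin, (2R,3S), is taken as the commercial starting material; reagents that only deliver protecting groups, metals or protons are named with SMILES but not numbered.

## Retrosynthetic overview

1. Target dimer ⇐ one-pot acid removal of eight MOM ethers and one TBS ether from a fully protected dimer.
2. Protected dimer ⇐ cut the diarylmethine C–aryl bond, not as the biomimetic quinone-methide Friedel–Crafts union, but as a stereoinvertive nickel-catalysed cross-coupling: the benzylic C2–O1 ether bond of an intact protected catechin is the electrophile, a C6-magnesiated protected catechin is the nucleophile.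
3. C6 Grignard reagent ⇐ directed ortho-metalation between the 5- and 7-OMOM groups of 3-O-TBS-tetra-O-MOM-catechin; electrophile ⇐ tetra-O-MOM-catechin as its magnesium 3-alkoxide.
4. Both partners ⇐ (+)-catechin, which supplies every carbon and three stereocentres unchanged; the fourth arises by inversion at C2 of the electrophile.
5. Ring order: no ring is built. Rings A, B and C of the lower flavan come intact from catechin; ring C of the upper unit is opened in the key step, which releases the upper phloroglucinol ring.

## Route

Step 1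
Reactants: 1 (+)-catechin
Product: 2 5,7,3',4'-tetra-O-MOM-(+)-catechin [(2R,3S)-2-[3,4-bis(methoxymethoxy)phenyl]-5,7-bis(methoxymethoxy)chroman-3-ol]
Conditions: MOMCl (4.4 equiv), K2CO3, acetone, 0 → 40 °C, Ar
Reagents that add atoms: chloromethyl methyl ether (MOMCl), COCCl
Why: The four phenoxides formed by K2CO3 are O-alkylated by MOMCl (Williamson-type acetal alkylation) much faster than the non-ionised secondary 3-OH, and the mild anhydrous base leaves both stereocentres untouched.

Step 2
Reactants: 2 5,7,3',4'-tetra-O-MOM-(+)-catechin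
Product: 3 3-O-TBS-5,7,3',4'-tetra-O-MOM-(+)-catechin [tert-butyl{[(2R,3S)-2-[3,4-bis(methoxymethoxy)phenyl]-5,7-bis(methoxymethoxy)chroman-3-yl]oxy}dimethylsilane]
Conditions: TBSCl, imidazole, DMF, rt → 40 °C
Reagents that add atoms: tert-butyldimethylsilyl chloride (TBSCl), CC(C)(C)[Si](C)(C)Cl
Why: Imidazole-promoted silylation of the only free hydroxyl puts a bulky, non-chelating group on O3, so that ring C of this unit is not activated by magnesium in step 3; no stereocentre is touched.

Step 3
Reactants: 3 3-O-TBS-5,7,3',4'-tetra-O-MOM-(+)-catechin; 2 5,7,3',4'-tetra-O-MOM-(+)-catechin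
Product: 7 protected dimer (1R,2S)-1-[(2R,3S)-2-[3,4-bis(methoxymethoxy)phenyl]-3-(tert-butyldimethylsilyloxy)-5,7-bis(methoxymethoxy)chroman-6-yl]-1-[3,4-bis(methoxymethoxy)phenyl]-3-[2-hydroxy-4,6-bis(methoxymethoxy)phenyl]propan-2-ol, via aryllithium 4 (not isolated), via aryl Grignard reagent 5 (not isolated), via chloromagnesium alkoxide 6 (not isolated)
Conditions: 3 (1.5 equiv), n-BuLi, THF, −20 → 0 °C; MgBr2·OEt2, 0 °C; separately 2, t-BuMgCl (1.0 equiv), THF, 0 °C; combine, NiCl2(Ph2PCH2CH2PPh2) (10 mol %), THF/PhMe, rt; aq NH4Cl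
Reagents that add atoms: none
Why: Proposed new method: directed ortho-metalation of 3 occurs at C6, the only position flanked by two chelating OMOM groups, and lithium-to-magnesium exchange gives 5; in 6 the magnesium bound to O3 chelates the ring oxygen O1 in a five-membered ring and activates the benzylic C2–O1 bond for SN2-type oxidative addition of zerovalent nickel with inversion (phenoxide leaving group), after which transmetalation with 5 and reductive elimination with retention form the C2–C6 bond with net inversion at the former C2, which is the required 1R diarylmethine once substituent priorities change, while the (S)-carbinol and the (2R,3S) centres of 5 are carried through unchanged and the non-chelating 3-OTBS group keeps the C2–O1 bond of 5 and of the product inert; the closest known reaction type is the stereospecific, invertive nickel-catalysed Kumada ring-opening cross-coupling of 2-aryl tetrahydropyrans and other benzylic ethers with Grignard reagents, which is accelerated by magnesium-chelating groups next to the leaving oxygen.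

Step 4
Reactants: 7 protected dimer
Product: 8 target dimer [(1R,2S)-1-[(2R,3S)-2-(3,4-dihydroxyphenyl)-3,5,7-trihydroxychroman-6-yl]-1-(3,4-dihydroxyphenyl)-3-(2,4,6-trihydroxyphenyl)propan-2-ol]
Conditions: HCl (1.25 M in MeOH), THF, rt, Ar
Reagents that add atoms: none
Why: Acid-catalysed acetal exchange with methanol removes the eight aryl MOM ethers and solvolyses the secondary TBS ether without breaking any bond at a stereocentre, so all four configurations are retained.

## Compound list

1 | (+)-catechin, (2R,3S)-2-(3,4-dihydroxyphenyl)chromane-3,5,7-triol | O[C@H]1Cc2c(O)cc(O)cc2O[C@@H]1c1ccc(O)c(O)c1 | starting material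
2 | 5,7,3',4'-tetra-O-MOM-(+)-catechin, (2R,3S)-2-[3,4-bis(methoxymethoxy)phenyl]-5,7-bis(methoxymethoxy)chroman-3-ol | O[C@H]1Cc2c(OCOC)cc(OCOC)cc2O[C@@H]1c1ccc(OCOC)c(OCOC)c1 | intermediate
3 | 3-O-TBS-5,7,3',4'-tetra-O-MOM-(+)-catechin, (2R,3S) | CC(C)(C)[Si](C)(C)O[C@H]1Cc2c(OCOC)cc(OCOC)cc2O[C@@H]1c1ccc(OCOC)c(OCOC)c1 | intermediate
4 | 6-lithio derivative of 3 (lithium at C6, between the 5- and 7-OMOM groups), (2R,3S) | CC(C)(C)[Si](C)(C)O[C@H]1Cc2c(OCOC)c([Li])c(OCOC)cc2O[C@@H]1c1ccc(OCOC)c(OCOC)c1 | intermediate
5 | 6-(bromomagnesio) derivative of 3, (2R,3S) | CC(C)(C)[Si](C)(C)O[C@H]1Cc2c(OCOC)c([Mg]Br)c(OCOC)cc2O[C@@H]1c1ccc(OCOC)c(OCOC)c1 | intermediate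
6 | chloromagnesium 3-alkoxide of 2, (2R,3S) | Cl[Mg]O[C@H]1Cc2c(OCOC)cc(OCOC)cc2O[C@@H]1c1ccc(OCOC)c(OCOC)c1 | intermediate
7 | protected dimer, (1R,2S)-1-[(2R,3S)-2-[3,4-bis(methoxymethoxy)phenyl]-3-(tert-butyldimethylsilyloxy)-5,7-bis(methoxymethoxy)chroman-6-yl]-1-[3,4-bis(methoxymethoxy)phenyl]-3-[2-hydroxy-4,6-bis(methoxymethoxy)phenyl]propan-2-ol | COCOc1cc(O)c(C[C@H](O)[C@H](c2ccc(OCOC)c(OCOC)c2)c2c(OCOC)cc3c(c2OCOC)C[C@H](O[Si](C)(C)C(C)(C)C)[C@@H](c2ccc(OCOC)c(OCOC)c2)O3)c(OCOC)c1 | intermediate
8 | target dimer, (1R,2S)-1-[(2R,3S)-2-(3,4-dihydroxyphenyl)-3,5,7-trihydroxychroman-6-yl]-1-(3,4-dihydroxyphenyl)-3-(2,4,6-trihydroxyphenyl)propan-2-ol | Oc1cc(O)c(C[C@H](O)[C@H](c2ccc(O)c(O)c2)c2c(O)cc3c(c2O)C[C@H](O)[C@@H](c2ccc(O)c(O)c2)O3)c(O)c1 | target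

## Summary

Total step count: 4. Longest linear sequence: 4 steps (1 → 2 → 3 → 7 → 8).

## Steps most likely to fail

**Step 3 (highest risk).** Nickel insertion into a benzylic C–O bond of a non-extended, electron-rich aryl ether has no direct precedent. Possible failures are partial lithiation at C8, sluggish oxidative addition, β-hydride elimination to a 1,3-diarylpropan-2-one, or attack on the MOM acetals. The fallback gives up cross-coupling for the thermal biomimetic union; it sets out from compound 1 and comes back to the route at compound 8. Heating 1 in degassed phosphate buffer (pH 6–7, 90–100 °C, Ar) opens ring C through the 4'-phenoxide to the ring-opened para-quinone methide F1. F1 is trapped in the flask at C6 of a second molecule of 1 by conjugate Friedel–Crafts addition, with facial selectivity set by the adjacent carbinol, the pathway by which the natural product is thought to arise. The C6-linked product 8 is separated from the C8-linked regioisomer on Sephadex LH-20 and by reversed-phase HPLC.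

**Step 4.** Nine protecting groups must leave in one pot, and the free undecahydroxy product is very polar, air-sensitive and hard to separate from partly deprotected material. The fallback is capture, purification and release through an ester derivative; it sets out from compound 7 and comes back at compound 8. After a short acid methanolysis the crude polyphenol is peracetylated (Ac2O, pyridine, DMAP) to the target dimer undecaacetate F2, which is stable and can be purified on silica. K2CO3 (cat.) in degassed MeOH at 0 °C under Ar, followed by neutralisation with an acidic resin, then releases 8.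

**Step 1.** Partial alkylation of the 3-OH, or incomplete alkylation of the phenols, would give mixtures that are hard to separate. The fallback masks the 3-OH temporarily; it sets out from compound 1 and comes back at compound 2. Ac2O/pyridine gives (+)-catechin pentaacetate F3. Hydrazine acetate in DMF at 0 °C cleaves only the four aryl acetates to give 3-O-acetyl-(+)-catechin F4. MOMCl/K2CO3 in acetone then gives 3-O-acetyl-5,7,3',4'-tetra-O-MOM-(+)-catechin F5, in which 3-O-alkylation is impossible. K2CO3 in MeOH removes the acetate to give 2.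

## Further compounds

F1 | step 3 | ring-opened para-quinone methide of (+)-catechin, (S)-carbinol | O=C1C=CC(=C[C@@H](O)Cc2c(O)cc(O)cc2O)C=C1O
F2 | step 4 | target dimer undecaacetate, (1R,2S) chain and (2R,3S) flavan | CC(=O)Oc1cc(OC(C)=O)c(C[C@H](OC(C)=O)[C@H](c2ccc(OC(C)=O)c(OC(C)=O)c2)c2c(OC(C)=O)cc3c(c2OC(C)=O)C[C@H](OC(C)=O)[C@@H](c2ccc(OC(C)=O)c(OC(C)=O)c2)O3)c(OC(C)=O)c1
F3 | step 1 | (+)-catechin pentaacetate, (2R,3S) | CC(=O)O[C@H]1Cc2c(OC(C)=O)cc(OC(C)=O)cc2O[C@@H]1c1ccc(OC(C)=O)c(OC(C)=O)c1
F4 | step 1 | 3-O-acetyl-(+)-catechin, (2R,3S) | CC(=O)O[C@H]1Cc2c(O)cc(O)cc2O[C@@H]1c1ccc(O)c(O)c1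
F5 | step 1 | 3-O-acetyl-5,7,3',4'-tetra-O-MOM-(+)-catechin, (2R,3S) | CC(=O)O[C@H]1Cc2c(OCOC)cc(OCOC)cc2O[C@@H]1c1ccc(OCOC)c(OCOC)c1
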